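**Plan**

1. Numbering (briarane-type): C1 = quaternary C–CH3; cyclopentene C1–C3–C2=C14–C13; cyclopentanone C1–C13–C12(=O)–C11(CH3,OH)–C10; nine-membered ring C1–C3–C4(OAc)–C5(=CH2)–C6(Cl)–C7(O)–C8(OH)–C9(OAc)–C10; lactone C7–O–C19(=O)–C17(CH3)–C8.
2. Retrosynthesis: cut C1–C3 (vinylcyclopropane to cyclopentene shift), then C2–C14 and C13–C1 (di-π-methane rearrangement). This leads back to a ten-membered 4-methyl-4-alkenylcyclohex-2-enone in which sp3 C1 sits between the C13=C14 enone π bond and the (Z)-C2=C3 π bond; this 1,4-diene array with the C12 enone as chromophore is the feature that makes the photochemical event possible.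
3. Further cuts: C2=C3 (ring-closing metathesis), C8–C17 (Reformatsky lactone annulation), C6–Cl/C7–O (epoxide opening), C6=C7 (Wittig), C8–C9 (acyl-anion addition), C1–C14/C10–C11 (Diels–Alder, ring A).
4. Forward: ring A (cyclohexenone), then the C7–C9 chain and union with the C3–C6 piece, then the γ-lactone, then the ten-membered ring; light turns rings 6/10 into 3/5/11; heat contracts 3/11 into the second five-membered ring and the nine-membered ring.
5. Stereochemistry: C1/C10 from a catalytic asymmetric Diels–Alder reaction; C11 and C9 by substrate control on ring A; C4 by lipase resolution; C7/C6 by catalyst-controlled epoxidation and invertive chloride opening; C8/C17 in the Reformatsky closure; C13/C14 (and inversion at C1) stereospecifically in the photochemical step; C3 in the suprafacial thermal shift.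

Key step: step 23

Remark (assumption on the chemistry): the C2=C3 bond of 37 is taken as Z, the geometry a ten-membered ring closed by metathesis should adopt; with the alkenyl group endo on the cyclopropane of 38, this geometry places C4 on the concave face at C3, as the target requires.

**Route**

Step 1
Reactants: 1 (tert-butyldimethylsilyloxy)acetaldehyde; 2 2-(triphenylphosphoranylidene)propanal
Product: 3 (E)-4-(tert-butyldimethylsilyloxy)-2-methylbut-2-enal
Conditions: toluene, 80 °C
Reagents that add atoms: none
Why: Wittig olefination with a formyl-stabilised ylide is E-selective and stops at the α-methyl enal, which is a poorer electrophile than 1.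

Step 2
Reactants: 4 pent-1-en-3-one
Product: 5 (Z)-3-(triisopropylsilyloxy)penta-1,3-diene
Conditions: i-Pr3SiOTf, Et3N, CH2Cl2, 0 °C
Reagents that add atoms: triisopropylsilyl trifluoromethanesulfonate, CC(C)[Si](OS(=O)(=O)C(F)(F)F)(C(C)C)C(C)C
Why: Soft enolisation of the ethyl ketone (silyl triflate and amine) gives the 2-silyloxydiene, the Z enol ether with the methyl group outside in the s-cis form being favoured.

Step 3
Reactants: 3 (E)-4-(tert-butyldimethylsilyloxy)-2-methylbut-2-enal; 5 (Z)-3-(triisopropylsilyloxy)penta-1,3-diene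
Product: 6 (1S,5S,6S)-6-[(tert-butyldimethylsilyloxy)methyl]-1,5-dimethyl-4-(triisopropylsilyloxy)cyclohex-3-ene-1-carbaldehyde
Conditions: (R)-3,3-diphenyl-1-(2-methylphenyl)tetrahydro-1H,3H-pyrrolo[1,2-c][1,3,2]oxazaborole activated with HN(SO2CF3)2 (20 mol%), CH2Cl2, −78 → −40 °C
Reagents that add atoms: none
Why: Catalytic enantioselective Diels–Alder reaction of an α-methyl enal bound s-trans to the chiral boron Lewis acid: the silyloxy group steers the methyl-bearing diene terminus (C11) to the β-carbon C10 and the CH2 terminus (C14) to C1, the E geometry of 3 fixes formyl (future C2) trans to CH2OSi (C9), face shielding by the catalyst (the enantiomer giving 6 as drawn is used) sets C1 and C10, and the C11 methine (endo isomer drawn) is planarised later.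

Step 4
Reactants: 6 Diels–Alder aldehyde
Product: 7 1-vinyl analogue of 6 (formyl converted to CH=CH2)
Conditions: Ph3PCH3Br, KOt-Bu, THF, 0 °C; then 6, −78 → 0 °C
Reagents that add atoms: methyltriphenylphosphonium bromide, C[P+](c1ccccc1)(c1ccccc1)c1ccccc1.[Br-]
Why: Wittig methylenation of the neopentyl aldehyde, far more electrophilic than the silyl enol ether, installs the C1 vinyl group (C2) without touching a stereocentre.

Step 5
Reactants: 7 vinyl silyl enol ether
Product: 8 5-[(tert-butyldimethylsilyloxy)methyl]-4,6-dimethyl-4-vinylcyclohex-2-en-1-one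
Conditions: Pd(OAc)2 (1.1 equiv), MeCN, 40 °C
Reagents that add atoms: none
Why: Saegusa–Ito oxidation: the regiodefined C12–C13 silyl enol ether gives a palladium enolate whose only β-hydrogens are on C14, so the C13=C14 enone results.

Step 6
Reactants: 8 ring-A enone
Product: 11 ring-A enone carrying the C11 tert-butyldimethylsilyloxy group cis to the C1 vinyl group (bis-silyl ether), via potassium dienolate 9 (not isolated), via potassium alkoxide 10 (not isolated)
Conditions: KN(SiMe3)2, THF, −78 °C; 2-(phenylsulfonyl)-3-phenyloxaziridine; then t-BuMe2SiOTf, −78 → 0 °C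
Reagents that add atoms: 2-(phenylsulfonyl)-3-phenyloxaziridine, O=S(=O)(c1ccccc1)N1OC1c1ccccc1; tert-butyldimethylsilyl trifluoromethanesulfonate, CC(C)(C)[Si](C)(C)OS(=O)(=O)C(F)(F)F
Why: α′-Deprotonation (C11 is the only enolisable site because C1 is quaternary) and electrophilic enolate hydroxylation by the N-sulfonyloxaziridine occur on the ring face opposite to the adjacent C10 CH2OSi group and the C1 methyl group, placing the C11 oxygen cis to the C1 vinyl group, and the alkoxide is silylated in the same flask.

Step 7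
Reactants: 11 bis-silyl ether
Product: 12 ring-A primary alcohol (C9 hydroxymethyl; C11 silyl ether kept)
Conditions: HF·pyridine, pyridine, THF, 0 °C
Reagents that add atoms: none
Why: Fluoride/acid cleavage of silyl ethers is much faster for the unhindered primary ether than for the tertiary one.

Step 8
Reactants: 12 ring-A primary alcohol
Product: 13 ring-A C9 aldehyde
Conditions: Dess–Martin periodinane, NaHCO3, CH2Cl2, 0 °C → rt
Reagents that add atoms: none
Why: Dess–Martin oxidation under buffered, non-basic conditions avoids epimerisation at C10 and β-elimination of the C11 silyloxy group.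

Step 9
Reactants: 13 ring-A C9 aldehyde; 14 ethyl vinyl ether
Product: 17 (9S)-C9 acetate carrying the 1-ethoxyvinyl group (C8 and C7), via 1-ethoxyvinyllithium 15 (not isolated), via lithium alkoxide 16 (not isolated)
Conditions: 14, t-BuLi, THF, −78 → 0 °C; 13, −78 °C; Ac2O, DMAP (cat.), −78 → 0 °C
Reagents that add atoms: acetic anhydride, CC(=O)OC(C)=O
Why: Addition of an acyl-anion equivalent to the aldehyde, which is far more reactive than the hindered C12 ketone; with the C11 oxygen held as a bulky non-chelating silyl ether the nucleophile enters anti to the C11 carbinol carbon (non-chelated 1,3-anti induction), setting C9, and the alkoxide is trapped as the acetate.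

Step 10
Reactants: 17 enol ether acetate
Product: 18 bromomethyl ketone (C8 ketone and C7 bromide)
Conditions: N-bromosuccinimide, NaHCO3, THF/H2O, 0 °C
Reagents that add atoms: N-bromosuccinimide, O=C1CCC(=O)N1Br; water, O
Why: Bromohydroxylation of the electron-rich enol ether (bromonium/oxocarbenium ion, water addition, loss of ethanol) gives the α-bromo ketone regiospecifically, the vinyl and enone alkenes being much less nucleophilic.

Step 11
Reactants: 18 bromomethyl ketone
Product: 20 acyl-stabilised phosphorus ylide of ring A, via phosphonium bromide 19 (not isolated)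
Conditions: PPh3, toluene, rt; then aq. Na2CO3, CH2Cl2
Reagents that add atoms: triphenylphosphine, c1ccc(cc1)P(c1ccccc1)c1ccccc1
Why: SN2 displacement of the primary α-bromo ketone by the phosphine and deprotonation of the acidic keto-phosphonium salt by carbonate give the isolable stabilised Wittig ylide, free of excess phosphine.

Step 12
Reactants: 21 (2-bromoallyloxy)(tert-butyl)dimethylsilane; 22 acrolein
Product: 25 rac-2-[(tert-butyldimethylsilyloxy)methyl]penta-1,4-dien-3-yl acetate, via 2-lithioallyl silyl ether 23 (not isolated), via lithium dienyl alkoxide 24 (not isolated)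
Conditions: t-BuLi (2 equiv), Et2O, −78 °C; 22; Ac2O, −78 → 0 °C
Reagents that add atoms: acetic anhydride, CC(=O)OC(C)=O
Why: Bromine–lithium exchange, 1,2-addition of the vinyllithium to acrolein and O-acetylation in one flask assemble C3–C6 (with C16) as the racemic bis-allylic acetate.

Step 13
Reactants: 25 racemic acetate
Product: 26 (S)-2-[(tert-butyldimethylsilyloxy)methyl]penta-1,4-dien-3-yl acetate
Conditions: lipase from Burkholderia cepacia (Amano PS), pH 7 phosphate buffer/acetone, 30 °C, to ca. 55% conversion
Reagents that add atoms: none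
Why: Enzymatic kinetic resolution: the lipase hydrolyses the R acetate (large 2-substituted allyl group against small vinyl group) and leaves the S acetate, which sets C4.

Step 14
Reactants: 26 (S)-acetate
Product: 27 (S)-2-(hydroxymethyl)penta-1,4-dien-3-yl acetate
Conditions: HF·pyridine, THF, 0 °C → rt
Reagents that add atoms: none
Why: Cleavage of the primary allylic silyl ether under mildly acidic conditions that do not induce acetyl migration.

Step 15
Reactants: 27 (S)-hydroxy acetate
Product: 28 (S)-2-formylpenta-1,4-dien-3-yl acetate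
Conditions: Dess–Martin periodinane, NaHCO3, CH2Cl2, 0 °C
Reagents that add atoms: none
Why: Dess–Martin oxidation of the primary allylic alcohol gives the 2-substituted acrolein, which has no α-hydrogen and so cannot enolise or eliminate the acetate.

Step 16
Reactants: 20 ring-A ylide; 28 (S)-aldehyde
Product: 29 (E)-dienone (C8 ketone, C6=C7, C5=CH2, C4 acetate, C3 vinyl)
Conditions: CH2Cl2, 40 °C
Reagents that add atoms: none
Why: Wittig olefination with the acyl-stabilised ylide under neutral conditions gives the (E)-enone and joins the fragments without endangering the base-sensitive C9 centre.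

Step 17
Reactants: 29 (E)-dienone
Product: 30 trans-(7S,6R)-epoxy ketone
Conditions: La(Oi-Pr)3 (10 mol%), (R)-BINOL (10 mol%), Ph3As=O (10 mol%), t-BuOOH (in decane), 4 Å molecular sieves, THF, rt
Reagents that add atoms: tert-butyl hydroperoxide, CC(C)(C)OO
Why: Catalytic asymmetric nucleophilic (Weitz–Scheffer-type) epoxidation: the lanthanum–BINOL peroxide binds s-cis acyclic E-enones and delivers oxygen to one face of C6=C7, setting C7 and C6 as the trans epoxide, whereas the s-trans ring enone with its neopentyl β-carbon and the isolated alkenes are not substrates.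

Step 18
Reactants: 30 epoxy ketone
Product: 31 anti chlorohydrin (C6 chloride, C7 hydroxyl, C8 ketone)
Conditions: HCl (1 M in Et2O), CH2Cl2, −60 → −20 °C
Reagents that add atoms: hydrogen chloride, Cl
Why: Acid-promoted epoxide opening by chloride at C6, the allylic carbon remote from the carbonyl group where positive charge can develop, proceeds with inversion and gives the anti chlorohydrin.

Step 19
Reactants: 31 chlorohydrin; 32 2-bromopropanoyl bromide
Product: 33 C7 2-bromopropanoate
Conditions: pyridine, CH2Cl2, −40 → 0 °C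
Reagents that add atoms: none
Why: O-Acylation of the only free hydroxyl group at low temperature introduces C17–C19 (both epimers at the bromine-bearing carbon converge).

Step 20
Reactants: 33 C7 2-bromopropanoate
Product: 35 β-hydroxy-γ-lactone (C8 hydroxyl cis to C6; C17 methyl cis to the hydroxyl), via zinc ester enolate 34 (not isolated)
Conditions: Zn (activated with Me3SiCl), THF, 0 °C → rt; then aq. NH4Cl
Reagents that add atoms: none
Why: Intramolecular Reformatsky reaction (5-exo aldol of the zinc enolate onto the C8 ketone): the tether from O7 forces C17 and O7 cis, the C9 chain takes the lactone face away from C6 so that the C8 hydroxyl is cis to C6, and the C17 methyl group settles trans to the C9 chain, the thermodynamically preferred and epimerisable position.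

Step 21
Reactants: 35 silyl-protected hydroxy lactone
Product: 36 seco-triene lactone with free C11 hydroxyl
Conditions: HF (48% aq.), MeCN, 0 °C → rt
Reagents that add atoms: none
Why: Hydrogen fluoride cleaves the tertiary silyl ether without affecting acetates, lactone or allylic chloride, and removes the bulk next to the C1 vinyl group before ring closure.

Step 22
Reactants: 36 seco-triene lactone
Product: 37 (2Z)-ten-membered briarane-type enone (4,9-diacetate, 6-chloride, 8,11-diol, 12-ketone, Δ2, Δ5(16), Δ13, 7,8-fused lactone)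
Conditions: RuCl2[1,3-bis(2,4,6-trimethylphenyl)imidazolidin-2-ylidene](=CH-C6H4-2-Oi-Pr) (second-generation Hoveyda–Grubbs catalyst, 10 mol%), toluene (1 mM), 80 °C
Reagents that add atoms: none
Why: Ring-closing metathesis starts at the less hindered C4 vinyl group and can close only on the C1 vinyl group (the 1,1-disubstituted C5=CH2 and the ring enone are unreactive), and a ten-membered ring should take up the new C2=C3 bond as the Z isomer.

Step 23
Reactants: 37 (2Z)-ten-membered enone
Product: 38 vinylcyclopropane (cyclopropane C1–C13–C14 fused to the C12 cyclopentanone; (Z)-C2=C3 endo on C14 within an eleven-membered ring)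
Conditions: hν (350 nm, Pyrex), degassed benzene, rt
Reagents that add atoms: none
Why: Di-π-methane rearrangement (the type B photorearrangement of a 4-alkyl-4-vinylcyclohex-2-enone, a photochemical 1,2-vinyl shift): n→π* excitation of the C12 enone and intersystem crossing give a triplet whose β-carbon C14 bonds to C2 of the C2=C3 alkene on sp3 C1, the cyclopropyldicarbinyl diradical opens at C1–C2, and the C1/C13 1,3-diradical collapses, so that C2–C14 and C13–C1 form while C1–C2 breaks. The closest known reaction type is the photochemical 1,2-aryl and 1,2-vinyl migration of 4,4-disubstituted cyclohexenones to 6-substituted bicyclo[3.1.0]hexan-2-ones. The transient cyclopropane C1–C2–C14 closes by 3-exo radical attack of C14 on C2, and the final cyclopropane C1–C13–C14 closes by 1,3-diradical recombination, which also contracts ring A to the cyclopentanone (C1, C10–C13) and enlarges the ten-membered ring to eleven members. C14 is controlled by the suprafacial migration of C2 across the ring-A face it already occupies (the alkenyl group ends endo), C13 by the obligatory cis fusion of the three-membered ring, and C1 is inverted because C13 bonds to the lobe opposite to the departing C2, so all three follow from the C1 configuration of 37. The step needs regioselectivity (vinyl shift, not a lumiketone-type skeletal change and not opening of C1–C14) and chemoselectivity: opening at C1–C2 keeps the carbonyl-stabilised radical at C13 and restores the C2=C3 π bond, and 350 nm light is absorbed only by the enone, so the allylic chloride, the acetates and the isolated alkenes are not excited.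

Step 24
Reactants: 38 vinylcyclopropane
Product: 39 target (CNP0145188.1)
Conditions: degassed 1,2-dichlorobenzene, sealed tube, 170 °C
Reagents that add atoms: none
Why: Thermal vinylcyclopropane–cyclopentene rearrangement (formal 1,3-shift of C1 from C14 to C3): the endocyclic C1–C14 bond, the cyclopropane bond that the eleven-membered ring holds parallel to the C2=C3 π system, should homolyse to a tertiary/allylic 1,3-diradical that recloses suprafacially at C3 with retention at C1, so the Z-positioned C4 turns to the concave face (setting C3), the five-membered rings are cis-fused, and the eleven-membered ring contracts to nine.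

**Compound list**

1 | (tert-butyldimethylsilyloxy)acetaldehyde | O=CCO[Si](C)(C)C(C)(C)C | starting material
2 | 2-(triphenylphosphoranylidene)propanal | CC(C=O)=P(c1ccccc1)(c1ccccc1)c1ccccc1 | starting material
3 | (E)-4-(tert-butyldimethylsilyloxy)-2-methylbut-2-enal | O=C/C(C)=C/CO[Si](C)(C)C(C)(C)C | intermediate
4 | pent-1-en-3-one | C=CC(=O)CC | starting material
5 | (Z)-3-(triisopropylsilyloxy)penta-1,3-diene | C=C/C(O[Si](C(C)C)(C(C)C)C(C)C)=C/C | intermediate
6 | (1S,5S,6S)-6-[(tert-butyldimethylsilyloxy)methyl]-1,5-dimethyl-4-(triisopropylsilyloxy)cyclohex-3-ene-1-carbaldehyde (formyl trans to CH2OSi; the C5 epimer converges) | O=C[C@@]1(C)CC=C(O[Si](C(C)C)(C(C)C)C(C)C)[C@@H](C)[C@@H]1CO[Si](C)(C)C(C)(C)C | intermediate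
7 | 1-vinyl analogue of 6 (CH=CH2 in place of CHO) | C=C[C@@]1(C)CC=C(O[Si](C(C)C)(C(C)C)C(C)C)[C@@H](C)[C@@H]1CO[Si](C)(C)C(C)(C)C | intermediate
8 | 5-[(tert-butyldimethylsilyloxy)methyl]-4,6-dimethyl-4-vinylcyclohex-2-en-1-one (vinyl trans to CH2OSi) | C=C[C@@]1(C)C=CC(=O)[C@@H](C)[C@@H]1CO[Si](C)(C)C(C)(C)C | intermediate
9 | potassium dienolate of 8 (C11=C12–O−) | C=C[C@@]1(C)C=CC([O-])=C(C)[C@@H]1CO[Si](C)(C)C(C)(C)C.[K+] | intermediate (not isolated)
10 | potassium C11 alkoxide (oxygen cis to the C1 vinyl group) | C=C[C@@]1(C)C=CC(=O)[C@@](C)([O-])[C@@H]1CO[Si](C)(C)C(C)(C)C.[K+] | intermediate (not isolated)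
11 | ring-A enone, C11 OSiMe2t-Bu cis to C1 vinyl, C9 CH2OSiMe2t-Bu | C=C[C@@]1(C)C=CC(=O)[C@@](C)(O[Si](C)(C)C(C)(C)C)[C@@H]1CO[Si](C)(C)C(C)(C)C | intermediate
12 | ring-A primary alcohol (C9 CH2OH) | C=C[C@@]1(C)C=CC(=O)[C@@](C)(O[Si](C)(C)C(C)(C)C)[C@@H]1CO | intermediate
13 | ring-A C9 aldehyde | C=C[C@@]1(C)C=CC(=O)[C@@](C)(O[Si](C)(C)C(C)(C)C)[C@@H]1C=O | intermediate
14 | ethyl vinyl ether | C=COCC | starting material
15 | 1-ethoxyvinyllithium | [Li]C(=C)OCC | intermediate (not isolated)
16 | lithium (9S)-alkoxide adduct | C=C[C@@]1(C)C=CC(=O)[C@@](C)(O[Si](C)(C)C(C)(C)C)[C@@H]1[C@H]([O-])C(=C)OCC.[Li+] | intermediate (not isolated)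
17 | (9S)-C9 acetate with 1-ethoxyvinyl group | C=C[C@@]1(C)C=CC(=O)[C@@](C)(O[Si](C)(C)C(C)(C)C)[C@@H]1[C@H](OC(C)=O)C(=C)OCC | intermediate
18 | bromomethyl ketone (C9 OAc, C8 C=O, C7 CH2Br) | C=C[C@@]1(C)C=CC(=O)[C@@](C)(O[Si](C)(C)C(C)(C)C)[C@@H]1[C@H](OC(C)=O)C(=O)CBr | intermediate
19 | keto-phosphonium bromide | C=C[C@@]1(C)C=CC(=O)[C@@](C)(O[Si](C)(C)C(C)(C)C)[C@@H]1[C@H](OC(C)=O)C(=O)C[P+](c2ccccc2)(c2ccccc2)c2ccccc2.[Br-] | intermediate (not isolated)
20 | acyl-stabilised ylide | C=C[C@@]1(C)C=CC(=O)[C@@](C)(O[Si](C)(C)C(C)(C)C)[C@@H]1[C@H](OC(C)=O)C(=O)C=P(c2ccccc2)(c2ccccc2)c2ccccc2 | intermediate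
21 | (2-bromoallyloxy)(tert-butyl)dimethylsilane | C=C(Br)CO[Si](C)(C)C(C)(C)C | starting material
22 | acrolein | C=CC=O | starting material
23 | 2-lithioallyl tert-butyldimethylsilyl ether | [Li]C(=C)CO[Si](C)(C)C(C)(C)C | intermediate (not isolated)
24 | lithium rac-2-[(tert-butyldimethylsilyloxy)methyl]penta-1,4-dien-3-olate | C=CC([O-])C(=C)CO[Si](C)(C)C(C)(C)C.[Li+] | intermediate (not isolated)
25 | rac-2-[(tert-butyldimethylsilyloxy)methyl]penta-1,4-dien-3-yl acetate | C=CC(OC(C)=O)C(=C)CO[Si](C)(C)C(C)(C)C | intermediate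
26 | (S)-2-[(tert-butyldimethylsilyloxy)methyl]penta-1,4-dien-3-yl acetate | C=C[C@H](OC(C)=O)C(=C)CO[Si](C)(C)C(C)(C)C | intermediate
27 | (S)-2-(hydroxymethyl)penta-1,4-dien-3-yl acetate | C=C[C@H](OC(C)=O)C(=C)CO | intermediate
28 | (S)-2-formylpenta-1,4-dien-3-yl acetate | C=C[C@H](OC(C)=O)C(=C)C=O | intermediate
29 | (E)-dienone | C=C[C@@]1(C)C=CC(=O)[C@@](C)(O[Si](C)(C)C(C)(C)C)[C@@H]1[C@H](OC(C)=O)C(=O)/C=C/C(=C)[C@@H](OC(C)=O)C=C | intermediate
30 | trans-(7S,6R)-epoxy ketone | C=C[C@@]1(C)C=CC(=O)[C@@](C)(O[Si](C)(C)C(C)(C)C)[C@@H]1[C@H](OC(C)=O)C(=O)[C@H]2O[C@@H]2C(=C)[C@@H](OC(C)=O)C=C | intermediate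
31 | anti chlorohydrin (C6 Cl, C7 OH) | C=C[C@@]1(C)C=CC(=O)[C@@](C)(O[Si](C)(C)C(C)(C)C)[C@@H]1[C@H](OC(C)=O)C(=O)[C@@H](O)[C@@H](Cl)C(=C)[C@@H](OC(C)=O)C=C | intermediate
32 | 2-bromopropanoyl bromide | CC(Br)C(=O)Br | starting material
33 | C7 2-bromopropanoate (epimers at CHBr) | C=C[C@@]1(C)C=CC(=O)[C@@](C)(O[Si](C)(C)C(C)(C)C)[C@@H]1[C@H](OC(C)=O)C(=O)[C@@H](OC(=O)C(C)Br)[C@@H](Cl)C(=C)[C@@H](OC(C)=O)C=C | intermediate
34 | zinc ester enolate | C=C[C@@]1(C)C=CC(=O)[C@@](C)(O[Si](C)(C)C(C)(C)C)[C@@H]1[C@H](OC(C)=O)C(=O)[C@@H](OC(O[Zn]Br)=CC)[C@@H](Cl)C(=C)[C@@H](OC(C)=O)C=C | intermediate (not isolated)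
35 | silyl-protected β-hydroxy-γ-lactone | C=C[C@@]1(C)C=CC(=O)[C@@](C)(O[Si](C)(C)C(C)(C)C)[C@@H]1[C@H](OC(C)=O)[C@]2(O)[C@@H](C)C(=O)O[C@H]2[C@@H](Cl)C(=C)[C@@H](OC(C)=O)C=C | intermediate
36 | seco-triene lactone, free C11 OH | C=C[C@@]1(C)C=CC(=O)[C@@](C)(O)[C@@H]1[C@H](OC(C)=O)[C@]2(O)[C@@H](C)C(=O)O[C@H]2[C@@H](Cl)C(=C)[C@@H](OC(C)=O)C=C | intermediate
37 | (2Z)-ten-membered briarane-type enone | C=C1[C@@H](OC(C)=O)/C=C\[C@@]2(C)C=CC(=O)[C@@](C)(O)[C@@H]2[C@H](OC(C)=O)[C@]3(O)[C@@H](C)C(=O)O[C@H]3[C@H]1Cl | intermediate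
38 | vinylcyclopropane (bicyclo[3.1.0]hexan-2-one, endo (Z)-alkenyl, eleven-membered ring) | C=C1[C@@H](OC(C)=O)/C=C\[C@H]2[C@H]3C(=O)[C@@](C)(O)[C@H]([C@H](OC(C)=O)[C@]4(O)[C@@H](C)C(=O)O[C@H]4[C@H]1Cl)[C@@]23C | intermediate
39 | target CNP0145188.1 | C=C1[C@@H](OC(C)=O)[C@H]2C=C[C@H]3C(=O)[C@@](C)(O)[C@H]([C@H](OC(C)=O)[C@]4(O)[C@@H](C)C(=O)O[C@H]4[C@H]1Cl)[C@@]23C | target

**Step count and risks**

Total: 24 steps. Longest linear sequence: 19 steps (steps 1, 3–11, 16–24).

Steps most likely to fail:

Step 22 (ring-closing metathesis). The catalyst should load onto the C4 vinyl group but may fail to engage the neopentyl C1 vinyl group, so that intermolecular metathesis or the strained E ring competes. Fallback: the ring is closed before the lactone is annulated, while C8 is still trigonal and the chain is not pinned. It sets out from 31: the same ruthenium catalyst at high dilution should give the macrocyclic hydroxy ketone F1; acylation with 32 (pyridine, CH2Cl2) gives the macrocyclic 2-bromopropanoate F2; the zinc Reformatsky closure, now on the ten-membered ring, gives the silyl-protected macrocyclic lactone F3; HF in MeCN returns to the route at 37.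

Step 24 (thermal 1,3-shift). The heat needed may instead homolyse the carbonyl-activated C13–C14 bond, trigger a homodienyl hydrogen shift from C10–H, or cause elimination of HCl. Fallback: the carbonyl activation is removed before heating. It sets out from 38: NaBH4/CeCl3·7H2O in MeOH at −40 °C (hydride from the face away from the cyclopropane) gives the cyclopropyl carbinol F4; thermolysis in toluene at 160–180 °C, for which the tertiary/allylic C1–C14 homolysis is then the only low-energy channel, gives the diquinane alcohol F5; Dess–Martin oxidation of the single secondary alcohol returns to the route at 39.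

Step 17 (asymmetric epoxidation). Facial control may be poor on this α′-acetoxy dienone, the hydroperoxide may attack an acetate, or C9 may epimerise under the weakly basic conditions. Fallback: a hydroxyl-directed, reagent-controlled epoxidation. It sets out from 29: Luche reduction (NaBH4, CeCl3·7H2O, MeOH, −78 °C; the C12 carbonyl is shielded by the quaternary silyloxy carbon) gives the dienyl alcohol F6 as C8 epimers; Sharpless asymmetric epoxidation (Ti(Oi-Pr)4, D-(−)-diethyl tartrate, t-BuOOH, −20 °C; the slow-reacting C8 epimer is re-oxidised with MnO2 and recycled) gives the epoxy alcohol F7; Dess–Martin oxidation returns to the route at 30.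

**Further compounds**

F1 | step 22 | macrocyclic hydroxy ketone (ten-membered ring closed; C8 ketone, C7 OH, C11 silyl ether) | C=C1[C@@H](OC(C)=O)/C=C\[C@@]2(C)C=CC(=O)[C@@](C)(O[Si](C)(C)C(C)(C)C)[C@@H]2[C@H](OC(C)=O)C(=O)[C@@H](O)[C@H]1Cl
F2 | step 22 | macrocyclic 2-bromopropanoate | C=C1[C@@H](OC(C)=O)/C=C\[C@@]2(C)C=CC(=O)[C@@](C)(O[Si](C)(C)C(C)(C)C)[C@@H]2[C@H](OC(C)=O)C(=O)[C@@H](OC(=O)C(C)Br)[C@H]1Cl
F3 | step 22 | silyl-protected macrocyclic lactone (C11 silyl ether of 37) | C=C1[C@@H](OC(C)=O)/C=C\[C@@]2(C)C=CC(=O)[C@@](C)(O[Si](C)(C)C(C)(C)C)[C@@H]2[C@H](OC(C)=O)[C@]3(O)[C@@H](C)C(=O)O[C@H]3[C@H]1Cl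
F4 | step 24 | cyclopropyl carbinol (C12 alcohol of 38) | C=C1[C@@H](OC(C)=O)/C=C\[C@H]2[C@H]3[C@@H](O)[C@@](C)(O)[C@H]([C@H](OC(C)=O)[C@]4(O)[C@@H](C)C(=O)O[C@H]4[C@H]1Cl)[C@@]23C
F5 | step 24 | diquinane alcohol (C12 alcohol of 39) | C=C1[C@@H](OC(C)=O)[C@H]2C=C[C@H]3[C@@H](O)[C@@](C)(O)[C@H]([C@H](OC(C)=O)[C@]4(O)[C@@H](C)C(=O)O[C@H]4[C@H]1Cl)[C@@]23C
F6 | step 17 | dienyl alcohol (C8 carbinol of 29, C8 epimers) | C=C[C@@]1(C)C=CC(=O)[C@@](C)(O[Si](C)(C)C(C)(C)C)[C@@H]1[C@H](OC(C)=O)C(O)/C=C/C(=C)[C@@H](OC(C)=O)C=C
F7 | step 17 | epoxy alcohol (C8 carbinol of 30) | C=C[C@@]1(C)C=CC(=O)[C@@](C)(O[Si](C)(C)C(C)(C)C)[C@@H]1[C@H](OC(C)=O)C(O)[C@H]2O[C@@H]2C(=C)[C@@H](OC(C)=O)C=C
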